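**Retrosynthetic overview**
- Feature: the five-membered ring C1–C7–C6–C5–C8 of the bicyclo[3.2.1]octenone is a cyclopentanone (C8=O). It carries methyl (C7), aryl (C6) and oxygen (C5) on three neighbouring carbons on alternating faces. These are the γ-, β- and α-positions of a 4-methylcyclopent-2-enone that comes from (R)-3-methylcyclopentanone.
- Last disconnections: C4–C5 is made by an intramolecular Mukaiyama aldol of a C5=C8 enol silane onto an (E)-2-methoxyenal arm on C1, which closes ring C1–C2–C3–C4–C5–C8. C2=C3 is made by a Still–Gennari-type olefination of a C1 aldehyde.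
- Key disconnection: C6–aryl and C5–O are made in one flask by aryl cuprate addition to the enone and hydroxylation of the C5 enolate that results.
- C1 is made quaternary before that, on the enone (allyl first, then CH2O anti to the methyl), where C1 is the only enolisable carbon.
- Ring order: the five-membered ring is bought with C7 in place. The six-membered ring is the only ring formed (step 18).

Key step: step 8

Remarks on the chemistry:
- The target numbering is used for all intermediates. "Top face" is the face of the five-membered ring that carries the aryl group.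
- Both C1 substituents are placed on the enone before the key step. After the key step, C1–H and C5–H would compete for the base, whereas in the enone the C5=C6 double bond leaves only C1 to be deprotonated.
- Stereocentres: C7 is bought and C1 is set in step 4. C6 is set in step 8. C5 is made in step 8, flattened in step 15 and re-set by the tether in step 18. C4 is set in step 18.

**Step 1**
Reactants: 1 (R)-3-methylcyclopentanone
Product: 3 (R)-trimethyl[(4-methylcyclopent-1-en-1-yl)oxy]silane, via lithium enolate 2 (not isolated)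
Conditions: LiN(i-Pr)2 (LDA), Me3SiCl (present from the start), THF, −78 °C
Reagents that add atoms: chlorotrimethylsilane, C[Si](C)(C)Cl
Why: Kinetic enolisation with O-silylation takes a proton from C5, the α-carbon that is not next to the methyl-bearing C7, the C7 centre is untouched, and the minor C1 regioisomer ends in step 2 as achiral 3-methylcyclopent-2-enone, which is separated and cannot lower the enantiopurity.

**Step 2**
Reactants: 3 (R)-trimethyl[(4-methylcyclopent-1-en-1-yl)oxy]silane
Product: 4 (S)-4-methylcyclopent-2-en-1-one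
Conditions: Pd(OAc)2 (10 mol %), O2 (1 atm), DMSO, 25 °C
Reagents that add atoms: none
Why: Saegusa–Ito oxidation, in which divalent palladium binds C5 of the enol silane and syn β-hydride elimination of C6–H gives the C5=C6 enone under neutral conditions that leave the γ-stereocentre C7 alone, while O2 returns zerovalent palladium to Pd(OAc)2.

**Step 3**
Reactants: 4 (S)-4-methylcyclopent-2-en-1-one
Product: 6 (4R,5S)-5-allyl-4-methylcyclopent-2-en-1-one, via lithium dienolate 5 (not isolated)
Conditions: LiN(i-Pr)2 (1.0 equiv), THF, −78 °C; allyl bromide, DMPU, −78 to −40 °C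
Reagents that add atoms: allyl bromide, C=CCBr
Why: Kinetic α'-deprotonation of a cyclopentenone and SN2 alkylation of the cross-conjugated dienolate, in which C1 is the only sp3 α-carbon because C5 is olefinic, the allyl group enters anti to the C7 methyl (a provisional C1 configuration), and low temperature without excess base keeps the cyclopentadiene-type C7–H in place.

**Step 4**
Reactants: 6 (4R,5S)-5-allyl-4-methylcyclopent-2-en-1-one
Product: 8 (4R,5R)-5-allyl-5-(hydroxymethyl)-4-methylcyclopent-2-en-1-one, via lithium dienolate 7 (not isolated)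
Conditions: LiN(i-Pr)2 (1.0 equiv), THF, −78 °C; CH2O (gas from cracked paraformaldehyde), −78 °C; aq. NH4Cl
Reagents that add atoms: formaldehyde, C=O
Why: Aldol addition of a fully substituted dienolate to monomeric formaldehyde, in which deprotonation can again occur only at C1 and the planar dienolate is attacked on the face opposite the adjacent C7 methyl, so that the CH2OH carbon (future C2) ends trans and the allyl group cis to the methyl, which sets the quaternary centre C1 as in the target.

**Step 5**
Reactants: 8 (4R,5R)-5-allyl-5-(hydroxymethyl)-4-methylcyclopent-2-en-1-one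
Product: 9 (4R,5R)-5-allyl-4-methyl-5-[(triethylsilyloxy)methyl]cyclopent-2-en-1-one
Conditions: Et3SiCl, imidazole, CH2Cl2, 0 °C
Reagents that add atoms: chlorotriethylsilane, CC[Si](Cl)(CC)CC
Why: Standard silylation of a primary alcohol, whose Et3Si ether blocks retro-aldol loss of formaldehyde in step 8 and can later be removed by mild acid without touching the aryl silyl ether.

**Step 6**
Reactants: 10 4-bromo-2-methoxyphenol
Product: 11 (4-bromo-2-methoxyphenoxy)(tert-butyl)dimethylsilane
Conditions: t-BuMe2SiCl, imidazole, DMF, 25 °C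
Reagents that add atoms: tert-butylchlorodimethylsilane, CC(C)(C)[Si](C)(C)Cl
Why: Standard phenol silylation, which removes the acidic proton before the organometallic steps.

**Step 7**
Reactants: 11 (4-bromo-2-methoxyphenoxy)(tert-butyl)dimethylsilane
Product: 12 4-(tert-butyldimethylsilyloxy)-3-methoxyphenylmagnesium bromide (titrated THF solution)
Conditions: Mg turnings, cat. BrCH2CH2Br, THF, 25–45 °C
Reagents that add atoms: magnesium, [Mg]
Why: Grignard formation by insertion of magnesium into the aryl C–Br bond, to which the aryl silyl and methyl ethers are inert.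

**Step 8**
Reactants: 9 (4R,5R)-5-allyl-4-methyl-5-[(triethylsilyloxy)methyl]cyclopent-2-en-1-one; 12 4-(tert-butyldimethylsilyloxy)-3-methoxyphenylmagnesium bromide
Product: 15 (2R,3R,4S,5S)-2-allyl-4-[4-(tert-butyldimethylsilyloxy)-3-methoxyphenyl]-5-hydroxy-3-methyl-2-[(triethylsilyloxy)methyl]cyclopentan-1-one, via diarylcuprate 13 (not isolated), via magnesium enolate 14 (not isolated)
Conditions: 12 (3 equiv), CuBr·SMe2 (1.5 equiv), THF, −78 to −40 °C; 9, −78 to −40 °C; MoO5·pyridine·HMPA (solid, excess), −40 to −20 °C; aq. Na2SO3/NH4Cl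
Reagents that add atoms: MoO5·pyridine·HMPA (oxodiperoxomolybdenum–pyridine–hexamethylphosphoric triamide), O=[Mo]12(OO1)OO2.c1ccncc1.CN(C)P(=O)(N(C)C)N(C)C
Why: Grignard reagent 12 and CuBr·SMe2 give cuprate 13, which binds the enone π-bond, forms a trivalent copper β-adduct and reductively eliminates to make the C6–aryl bond, leaving magnesium enolate 14, whose double bond can lie only between C8 and C5 because C1 is quaternary. The solid molybdenum peroxide then transfers one peroxo oxygen to C5 of 14 in the same flask and makes the C5–O bond. The closest known reaction type is the tandem vicinal difunctionalisation of cyclopentenones (cuprate conjugate addition followed by trapping of the regiodefined enolate), here with enolate hydroxylation as the trapping event, and no ring is closed. C6 is controlled by the methyl group on the adjacent C7, which sends the aryl group to the opposite (top) face, and C5 is controlled by the new aryl group, which sends oxygen to the bottom face, so that methyl, aryl and oxygen alternate. The step needs 1,4- over 1,2-addition (secured by the soft cuprate), face selectivity at C6 (secured by C7, since the CH2OSiEt3 arm on C1 is one carbon further away) and enough oxidant, because Me2S and the arylcopper by-product also consume it. Only the C5–O bond and the C6 configuration are carried to the target, since C5 is flattened in step 15 and re-set in step 18.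

**Step 9**
Reactants: 15 (the hydroxy ketone of step 8)
Product: 16 (2R,3R,4S,5S)-2-allyl-4-[4-(tert-butyldimethylsilyloxy)-3-methoxyphenyl]-5-methoxy-3-methyl-2-[(triethylsilyloxy)methyl]cyclopentan-1-one
Conditions: MeOTf, 2,6-di-tert-butyl-4-methylpyridine, CH2Cl2, 25–40 °C
Reagents that add atoms: methyl trifluoromethanesulfonate, COS(=O)(=O)C(F)(F)F
Why: O-Alkylation with a hard methylating agent and a hindered non-nucleophilic pyridine base, chosen because alkoxide conditions would invite enediol tautomerism of the α-ketol, so that no C–H is deprotonated and all stereocentres stay.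

**Step 10**
Reactants: 16 (the methyl ether of step 9)
Product: 17 (2R,3R,4S,5S)-2-allyl-4-[4-(tert-butyldimethylsilyloxy)-3-methoxyphenyl]-2-(hydroxymethyl)-5-methoxy-3-methylcyclopentan-1-one
Conditions: PPTS (cat.), MeOH/CH2Cl2, 0 to 25 °C
Reagents that add atoms: none
Why: Acid-catalysed methanolysis of silyl ethers, which cleaves the alkyl Et3Si ether quickly and the aryl t-BuMe2Si ether only slowly.

**Step 11**
Reactants: 17 (the primary alcohol of step 10)
Product: 18 (1R,2R,3S,4S)-1-allyl-3-[4-(tert-butyldimethylsilyloxy)-3-methoxyphenyl]-4-methoxy-2-methyl-5-oxocyclopentane-1-carbaldehyde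
Conditions: Dess–Martin periodinane, CH2Cl2, 0 to 25 °C
Reagents that add atoms: none
Why: Dess–Martin oxidation of a neopentyl primary alcohol under near-neutral conditions, giving an aldehyde (C2) without α-hydrogen so that C1 cannot epimerise.

**Step 12**
Reactants: 19 methyl 2-[bis(2,2,2-trifluoroethoxy)phosphoryl]acetate
Product: 20 methyl 2-[bis(2,2,2-trifluoroethoxy)phosphoryl]-2-diazoacetate
Conditions: 4-acetamidobenzenesulfonyl azide, DBU, MeCN, 0 to 25 °C
Reagents that add atoms: 4-acetamidobenzenesulfonyl azide, CC(=O)Nc1ccc(cc1)S(=O)(=O)N=[N+]=[N-]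
Why: Regitz diazo transfer to a doubly activated methylene group.

**Step 13**
Reactants: 20 methyl 2-[bis(2,2,2-trifluoroethoxy)phosphoryl]-2-diazoacetate
Product: 21 methyl 2-[bis(2,2,2-trifluoroethoxy)phosphoryl]-2-methoxyacetate
Conditions: Rh2(OAc)4 (1 mol %), MeOH (5 equiv), ClCH2CH2Cl, 80 °C
Reagents that add atoms: methanol, CO
Why: Rhodium carbenoid O–H insertion, the established way from diazophosphonoacetates to 2-alkoxyphosphonoacetates, run without base so that the trifluoroethyl esters on phosphorus are not exchanged.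

**Step 14**
Reactants: 18 (the aldehyde of step 11); 21 methyl 2-[bis(2,2,2-trifluoroethoxy)phosphoryl]-2-methoxyacetate
Product: 23 methyl (E)-3-{(1R,2R,3S,4S)-1-allyl-3-[4-(tert-butyldimethylsilyloxy)-3-methoxyphenyl]-4-methoxy-2-methyl-5-oxocyclopentyl}-2-methoxyprop-2-enoate, via potassium phosphonate 22 (not isolated)
Conditions: 21, KN(SiMe3)2, 18-crown-6, THF, −78 °C; then 18, −78 to −40 °C
Reagents that add atoms: none
Why: Still–Gennari variant of the Horner–Wadsworth–Emmons olefination, in which the electron-poor phosphonate makes collapse of the first adduct faster than its reversal, so that the kinetic alkene with C1 cis to the ester carbon C4 (E, C1 trans to OMe) should prevail, which is the only geometry from which C4 can reach C5 and which the ordinary dimethyl phosphonate would not give, while the aldehyde reacts in preference to the ketone flanked by C1 and C5.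

**Step 15**
Reactants: 23 (the (E)-ester of step 14)
Product: 24 methyl (E)-3-{(1R,4S,5R)-1-allyl-2-(tert-butyldimethylsilyloxy)-4-[4-(tert-butyldimethylsilyloxy)-3-methoxyphenyl]-3-methoxy-5-methylcyclopent-2-en-1-yl}-2-methoxyprop-2-enoate
Conditions: t-BuMe2SiOTf, Et3N, CH2Cl2, 0 to 25 °C
Reagents that add atoms: tert-butyldimethylsilyl trifluoromethanesulfonate, CC(C)(C)[Si](C)(C)OS(=O)(=O)C(F)(F)F
Why: Soft enolisation with silyl triflate and amine, in which C5–H is the only α-hydrogen because C1 is quaternary, so that a single C5=C8 enol silane forms that masks C8=O against the hydride of step 16 and serves as the nucleophile of step 18.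

**Step 16**
Reactants: 24 (the enol silane ester of step 15)
Product: 25 (E)-3-{(1R,4S,5R)-1-allyl-2-(tert-butyldimethylsilyloxy)-4-[4-(tert-butyldimethylsilyloxy)-3-methoxyphenyl]-3-methoxy-5-methylcyclopent-2-en-1-yl}-2-methoxyprop-2-en-1-ol
Conditions: i-Bu2AlH (2.5 equiv), CH2Cl2, −78 °C; aq. potassium sodium tartrate
Reagents that add atoms: none
Why: 1,2-Reduction of an unsaturated ester to the allylic alcohol by an aluminium hydride, which leaves the enol silane, the aryl silyl ether, both alkenes and the alkene geometry untouched, and whose non-acidic work-up spares the two enol ethers.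

**Step 17**
Reactants: 25 (the allylic alcohol of step 16)
Product: 26 (E)-3-{(1R,4S,5R)-1-allyl-2-(tert-butyldimethylsilyloxy)-4-[4-(tert-butyldimethylsilyloxy)-3-methoxyphenyl]-3-methoxy-5-methylcyclopent-2-en-1-yl}-2-methoxyprop-2-enal
Conditions: MnO2 (activated, excess), CH2Cl2, 25 °C
Reagents that add atoms: none
Why: Selective allylic alcohol oxidation on MnO2 under neutral heterogeneous conditions, which should neither protonate the electron-rich enol silane nor isomerise the crowded (E)-enal, which is used at once.

**Step 18**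
Reactants: 26 (the enal of step 17)
Product: 28 (1R,4S,5R,6S,7R)-1-allyl-6-[4-(tert-butyldimethylsilyloxy)-3-methoxyphenyl]-4-hydroxy-3,5-dimethoxy-7-methylbicyclo[3.2.1]oct-2-en-8-one, via difluoroboryl aldolate 27 (not isolated)
Conditions: BF3·OEt2 (1.1 equiv), CH2Cl2, −78 °C; aq. NaHCO3
Reagents that add atoms: none
Why: Intramolecular Mukaiyama aldol, a 6-(enolendo)-exo-trig closure of ring C1–C2–C3–C4–C5–C8, in which the arm hangs from the top face of C1 so that C4 can reach C5 only from that face, which re-creates C5 with OMe on the bottom face whatever its earlier configuration, and in which monodentate BF3 allows an open transition state with the C4=O dipole turned away from the C8–O bond, which should place the carbinol oxygen anti to C8 as (4S) requires, any C4 silyl ether from silyl transfer being cleaved in step 19.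

**Step 19**
Reactants: 28 (the silyl-protected bicycle of step 18)
Product: 29 (1R,4S,5R,6S,7R)-1-allyl-4-hydroxy-6-(4-hydroxy-3-methoxyphenyl)-3,5-dimethoxy-7-methylbicyclo[3.2.1]oct-2-en-8-one (target)
Conditions: Bu4NF, AcOH (1:1), THF, 0 °C
Reagents that add atoms: none
Why: Fluoride cleavage of the aryl silyl ether, buffered with AcOH so that neither phenoxide nor alkoxide builds up and the β-hydroxy ketone C4–C5–C8 is not opened by retro-aldol reaction, while the enol ether and allyl group are inert.

**Compound list**
1 | (R)-3-methylcyclopentanone | C[C@@H]1CCC(=O)C1 | starting material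
2 | lithium (R)-4-methylcyclopent-1-en-1-olate | C[C@@H]1CC=C(O[Li])C1 | intermediate
3 | (R)-trimethyl[(4-methylcyclopent-1-en-1-yl)oxy]silane | C[C@@H]1CC=C(O[Si](C)(C)C)C1 | intermediate
4 | (S)-4-methylcyclopent-2-en-1-one | O=C1C=C[C@@H](C)C1 | intermediate
5 | lithium cross-conjugated dienolate of 4 | C[C@@H]1C=CC(O[Li])=C1 | intermediate
6 | (4R,5S)-5-allyl-4-methylcyclopent-2-en-1-one | O=C1C=C[C@@H](C)[C@@H]1CC=C | intermediate
7 | lithium cross-conjugated dienolate of 6 | C[C@@H]1C=CC(O[Li])=C1CC=C | intermediate
8 | (4R,5R)-5-allyl-5-(hydroxymethyl)-4-methylcyclopent-2-en-1-one | O=C1C=C[C@@H](C)[C@@]1(CO)CC=C | intermediate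
9 | (4R,5R)-5-allyl-4-methyl-5-[(triethylsilyloxy)methyl]cyclopent-2-en-1-one | O=C1C=C[C@@H](C)[C@@]1(CO[Si](CC)(CC)CC)CC=C | intermediate
10 | 4-bromo-2-methoxyphenol | COc1cc(Br)ccc1O | starting material
11 | (4-bromo-2-methoxyphenoxy)(tert-butyl)dimethylsilane | COc1cc(Br)ccc1O[Si](C)(C)C(C)(C)C | intermediate
12 | 4-(tert-butyldimethylsilyloxy)-3-methoxyphenylmagnesium bromide | COc1cc([Mg]Br)ccc1O[Si](C)(C)C(C)(C)C | intermediate
13 | bromomagnesium bis[4-(tert-butyldimethylsilyloxy)-3-methoxyphenyl]cuprate | COc1cc([Cu-]c2ccc(O[Si](C)(C)C(C)(C)C)c(OC)c2)ccc1O[Si](C)(C)C(C)(C)C.[Mg+]Br | intermediate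
14 | bromomagnesium C5=C8 enolate of the conjugate adduct | Br[Mg]OC1=C[C@H](c2ccc(O[Si](C)(C)C(C)(C)C)c(OC)c2)[C@@H](C)[C@@]1(CO[Si](CC)(CC)CC)CC=C | intermediate
15 | (2R,3R,4S,5S)-2-allyl-4-[4-(tert-butyldimethylsilyloxy)-3-methoxyphenyl]-5-hydroxy-3-methyl-2-[(triethylsilyloxy)methyl]cyclopentan-1-one | O=C1[C@@H](O)[C@H](c2ccc(O[Si](C)(C)C(C)(C)C)c(OC)c2)[C@@H](C)[C@@]1(CO[Si](CC)(CC)CC)CC=C | intermediate
16 | 5-O-methyl ether of 15 | O=C1[C@@H](OC)[C@H](c2ccc(O[Si](C)(C)C(C)(C)C)c(OC)c2)[C@@H](C)[C@@]1(CO[Si](CC)(CC)CC)CC=C | intermediate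
17 | (2R,3R,4S,5S)-2-allyl-4-aryl-2-(hydroxymethyl)-5-methoxy-3-methylcyclopentan-1-one (aryl as in 15) | O=C1[C@@H](OC)[C@H](c2ccc(O[Si](C)(C)C(C)(C)C)c(OC)c2)[C@@H](C)[C@@]1(CO)CC=C | intermediate
18 | (1R,2R,3S,4S)-1-allyl-3-aryl-4-methoxy-2-methyl-5-oxocyclopentane-1-carbaldehyde (aryl as in 15) | O=C1[C@@H](OC)[C@H](c2ccc(O[Si](C)(C)C(C)(C)C)c(OC)c2)[C@@H](C)[C@@]1(C=O)CC=C | intermediate
19 | methyl 2-[bis(2,2,2-trifluoroethoxy)phosphoryl]acetate | COC(=O)CP(=O)(OCC(F)(F)F)OCC(F)(F)F | starting material
20 | methyl 2-[bis(2,2,2-trifluoroethoxy)phosphoryl]-2-diazoacetate | COC(=O)C(=[N+]=[N-])P(=O)(OCC(F)(F)F)OCC(F)(F)F | intermediate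
21 | methyl 2-[bis(2,2,2-trifluoroethoxy)phosphoryl]-2-methoxyacetate | COC(=O)C(OC)P(=O)(OCC(F)(F)F)OCC(F)(F)F | intermediate
22 | potassium salt of the carbanion of 21 | [K+].COC(=O)[C-](OC)P(=O)(OCC(F)(F)F)OCC(F)(F)F | intermediate
23 | (E)-2-methoxyacrylate with C1 cis to the ester | O=C1[C@@H](OC)[C@H](c2ccc(O[Si](C)(C)C(C)(C)C)c(OC)c2)[C@@H](C)[C@@]1(/C=C(/OC)C(=O)OC)CC=C | intermediate
24 | C5=C8 tert-butyldimethylsilyl enol ether of 23 | CC(C)(C)[Si](C)(C)OC1=C(OC)[C@H](c2ccc(O[Si](C)(C)C(C)(C)C)c(OC)c2)[C@@H](C)[C@@]1(/C=C(/OC)C(=O)OC)CC=C | intermediate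
25 | (E)-allylic alcohol from 24 | CC(C)(C)[Si](C)(C)OC1=C(OC)[C@H](c2ccc(O[Si](C)(C)C(C)(C)C)c(OC)c2)[C@@H](C)[C@@]1(/C=C(/OC)CO)CC=C | intermediate
26 | (E)-2-methoxyenal from 25 | CC(C)(C)[Si](C)(C)OC1=C(OC)[C@H](c2ccc(O[Si](C)(C)C(C)(C)C)c(OC)c2)[C@@H](C)[C@@]1(/C=C(/OC)C=O)CC=C | intermediate
27 | C4 O-difluoroboryl aldolate | C=CC[C@@]12C=C(OC)[C@H](OB(F)F)[C@@](OC)(C1=O)[C@H](c1ccc(O[Si](C)(C)C(C)(C)C)c(OC)c1)[C@H]2C | intermediate
28 | (1R,4S,5R,6S,7R)-1-allyl-6-[4-(tert-butyldimethylsilyloxy)-3-methoxyphenyl]-4-hydroxy-3,5-dimethoxy-7-methylbicyclo[3.2.1]oct-2-en-8-one | C=CC[C@@]12C=C(OC)[C@H](O)[C@@](OC)(C1=O)[C@H](c1ccc(O[Si](C)(C)C(C)(C)C)c(OC)c1)[C@H]2C | intermediate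
29 | (1R,4S,5R,6S,7R)-1-allyl-4-hydroxy-6-(4-hydroxy-3-methoxyphenyl)-3,5-dimethoxy-7-methylbicyclo[3.2.1]oct-2-en-8-one | C=CC[C@@]12C=C(OC)[C@H](O)[C@@](OC)(C1=O)[C@H](c1ccc(O)c(OC)c1)[C@H]2C | target

**Total step count:** 19
**Longest linear sequence:** 15 steps (1–5, 8–11, 14–19)

**Steps most likely to fail**

**Risk at step 8.** Oxygen transfer to a magnesium enolate in the presence of arylcopper and Me2S may be slow and wasteful. Simple protonation, over-oxidation, or aldol coupling between enolate and product could then take over.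

The fallback sets out from 9 and 12 and comes back at 15.
- The same cuprate addition is run with Me3SiCl present, and the trimethylsilyl enol ether F1 is isolated.
- A Rubottom oxidation with one equivalent of dimethyldioxirane (acetone/CH2Cl2, −78 °C) attacks the electron-rich enol silane, not the allyl group. It does so on the face opposite the aryl group and gives the α-silyloxy ketone F2.
- Brief treatment with citric acid in MeOH removes the Me3Si group and returns 15.

The same two bonds are made, but in two operations and without any metal enolate meeting the oxidant.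

**Risk at step 18.** The aldehyde oxygen may turn toward C8 instead of away from it, because the C6 aryl group crowds the other quadrant. That would mean poor or reversed facial selectivity at C4.

The fallback sets out from 26 and comes back at 28. It sets C4 by hydride delivery instead of by the aldol.
- The ring is closed with TiCl4 (CH2Cl2, −78 °C) without regard to C4, which should give the C4-epimeric ketol F3.
- Dess–Martin oxidation gives the bicyclic 4,8-dione F4.
- Luche reduction (NaBH4, CeCl3·7H2O, MeOH, −78 °C) delivers hydride to C4 from the face turned toward C8, because the other face lies under the aryl ring. This pushes the oxygen into the (4S) position of 28.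
- The C8 carbonyl is flanked by two fully substituted carbons. It is screened by the C7 methyl on one face and by the C2–C4 bridge on the other, which should hold it back.

**Risk at step 14.** Kinetic control may erode and place C1 trans to the ester, from where ring closure is impossible. The formyl group may also be lost by retro-Claisen cleavage under the basic conditions.

The fallback sets out from 18 and comes back at 28. It lets the C2=C3 bond arise inside the ring, where it can only be cis.
- The lithium enolate of methyl methoxyacetate (LiN(i-Pr)2, THF, −78 °C) adds to the aldehyde to give the β-hydroxy-α-methoxy ester F5. This is a mixture at C2 and C3, and both centres are destroyed later.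
- t-BuMe2SiOTf/Et3N silylates the C2 hydroxyl and forms the C5=C8 enol silane, giving the bis-silyl ester F6.
- i-Bu2AlH (1.1 equiv, toluene, −78 °C) stops at the α-methoxy aldehyde F7.
- BF3·OEt2 closes the saturated ring to the bicyclic ketol F8.
- Dess–Martin oxidation gives the saturated 4,8-dione F9.
- DBU expels the β-silyloxy group by E1cB elimination to give the dione F4, which is reduced to 28 as described for step 18.

**Further compounds**
F1 | step 8 | trimethylsilyl enol ether of the conjugate adduct | C[Si](C)(C)OC1=C[C@H](c2ccc(O[Si](C)(C)C(C)(C)C)c(OC)c2)[C@@H](C)[C@@]1(CO[Si](CC)(CC)CC)CC=C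
F2 | step 8 | 5-(trimethylsilyloxy) ketone (O-trimethylsilyl derivative of 15) | O=C1[C@@H](O[Si](C)(C)C)[C@H](c2ccc(O[Si](C)(C)C(C)(C)C)c(OC)c2)[C@@H](C)[C@@]1(CO[Si](CC)(CC)CC)CC=C
F3 | step 18 | (4R)-epimer of 28 | C=CC[C@@]12C=C(OC)[C@@H](O)[C@@](OC)(C1=O)[C@H](c1ccc(O[Si](C)(C)C(C)(C)C)c(OC)c1)[C@H]2C
F4 | step 18 | 1-allyl-6-aryl-3,5-dimethoxy-7-methylbicyclo[3.2.1]oct-2-ene-4,8-dione (aryl as in 28) | C=CC[C@@]12C=C(OC)C(=O)[C@@](OC)(C1=O)[C@H](c1ccc(O[Si](C)(C)C(C)(C)C)c(OC)c1)[C@H]2C
F5 | step 14 | β-hydroxy-α-methoxy ester from 18 (mixture at C2 and C3) | O=C1[C@@H](OC)[C@H](c2ccc(O[Si](C)(C)C(C)(C)C)c(OC)c2)[C@@H](C)[C@@]1(C(O)C(OC)C(=O)OC)CC=C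
F6 | step 14 | C2 silyl ether and C5=C8 enol silane of F5 | CC(C)(C)[Si](C)(C)OC1=C(OC)[C@H](c2ccc(O[Si](C)(C)C(C)(C)C)c(OC)c2)[C@@H](C)[C@@]1(C(O[Si](C)(C)C(C)(C)C)C(OC)C(=O)OC)CC=C
F7 | step 14 | α-methoxy aldehyde from F6 | CC(C)(C)[Si](C)(C)OC1=C(OC)[C@H](c2ccc(O[Si](C)(C)C(C)(C)C)c(OC)c2)[C@@H](C)[C@@]1(C(O[Si](C)(C)C(C)(C)C)C(OC)C=O)CC=C
F8 | step 14 | saturated bicyclic ketol (mixture at C2, C3 and C4) | C=CC[C@@]12C(O[Si](C)(C)C(C)(C)C)C(OC)C(O)[C@@](OC)(C1=O)[C@H](c1ccc(O[Si](C)(C)C(C)(C)C)c(OC)c1)[C@H]2C
F9 | step 14 | saturated bicyclic 4,8-dione (mixture at C2 and C3) | C=CC[C@@]12C(O[Si](C)(C)C(C)(C)C)C(OC)C(=O)[C@@](OC)(C1=O)[C@H](c1ccc(O[Si](C)(C)C(C)(C)C)c(OC)c1)[C@H]2C
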